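**Plan**

1. Cuts: the O5/O6 catechol is masked as one diphenylmethylene ketal. Ring B is cut at C2'–C3' and C1'–C6' (retro-[4+2], with the C6'–O bridge restored), leaving a 2-ethynylchromone and 3-methoxyfuran.
2. Enabling feature: in ring B the hydroxyl carbon C3' and the methoxy carbon C4' are adjacent, and C4' is para to C1'. This matches O1–C2 and C3–OMe of 3-methoxyfuran, so the furan oxygen ends as the 3'-OH and the furan methoxy as the 4'-OMe.
3. Further cuts: the C≡C bond (one-carbon homologation of a 2-formylchromone), C2–C3 and O1–C2 of ring C (oxalate Claisen condensation, cyclodehydration), C4–C4a (Fries shift), and two ring A C–O bonds (phenol-to-quinone oxidation, Thiele–Winter acetoxylation).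
4. Forward order: ring A is bought as 2,3-dimethoxyphenol and raised to the penta-oxygenated level, ring C is closed onto it, ring B is closed last, and the ketal is then removed.
5. Stereochemistry: the target has no stereocentre, axis or stereogenic double bond and is a single achiral compound. The two bridgehead centres of the cycloadduct are transient and vanish on aromatisation.

Key step: step 10

Remark: because the target is achiral, the demand for a single stereoisomer is met without any asymmetric step.
Remark: the non-isolated Fries intermediate of step 3 is drawn as the isomer formed by shift of the acetate next to the methoxy group. Shift of the other flanking acetate would give a positional isomer that is hydrolysed to the same triol.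

**Step 1**
Reactants: 1 2,3-dimethoxyphenol
Product: 2 2,3-dimethoxy-1,4-benzoquinone
Conditions: (KSO3)2NO (2.5 equiv), KH2PO4 buffer, H2O/acetone, 0 °C → rt
Reagents that add atoms: potassium nitrosodisulfonate (Fremy's salt), [O]N(S(=O)(=O)[O-])S(=O)(=O)[O-].[K+].[K+]
Why: Teuber oxidation: Fremy's radical abstracts the phenolic hydrogen and a second equivalent delivers oxygen to the free para carbon, which is the standard conversion of a para-unsubstituted phenol into the 1,4-quinone.

**Step 2**
Reactants: 2 2,3-dimethoxy-1,4-benzoquinone
Product: 3 5,6-dimethoxybenzene-1,2,4-triyl triacetate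
Conditions: Ac2O, conc. H2SO4 (cat.), 0 → 25 °C
Reagents that add atoms: acetic anhydride, CC(=O)OC(C)=O
Why: Thiele–Winter acetoxylation: acid-catalysed conjugate addition of acetic anhydride to the unsubstituted C5=C6 edge, enolisation and peracetylation give the triacetate, and the C2 symmetry of 2 allows only one regioisomer.

**Step 3**
Reactants: 3 5,6-dimethoxybenzene-1,2,4-triyl triacetate
Product: 5 2,3,6-trihydroxy-4,5-dimethoxyacetophenone, via Fries diacetate 4 (not isolated)
Conditions: BF3·OEt2 (6 equiv), PhCl, 85 °C, Ar; then 2 M aq. HCl, THF, 60 °C, Ar; Na2S2O4 wash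
Reagents that add atoms: none
Why: Fries rearrangement: the BF3-released acylium ion can only attack the single free ring carbon, which lies para to a methoxy group and between two oxygens, and the later acid hydrolysis removes the remaining acetates without exposing the oxidation-prone hydroxyhydroquinone to base.

**Step 4**
Reactants: 5 2,3,6-trihydroxy-4,5-dimethoxyacetophenone
Product: 6 1-(5-hydroxy-6,7-dimethoxy-2,2-diphenyl-1,3-benzodioxol-4-yl)ethanone (the 2,3-O-diphenylmethylene ketal of 5)
Conditions: Ph2CCl2 (1.2 equiv), Ph2O, 170 °C, Ar, 30 min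
Reagents that add atoms: dichlorodiphenylmethane, ClC(Cl)(c1ccccc1)c1ccccc1
Why: Catechol ketalisation with dichlorodiphenylmethane: only the vicinal C2 and C3 hydroxyls can close a five-membered 1,3-dioxole, so the isolated C6 hydroxyl that will become O1 stays free.

**Step 5**
Reactants: 6 1-(5-hydroxy-6,7-dimethoxy-2,2-diphenyl-1,3-benzodioxol-4-yl)ethanone; 7 diethyl oxalate
Product: 9 ethyl 5,6-(diphenylmethylenedioxy)-7,8-dimethoxy-4-oxo-4H-chromene-2-carboxylate, via diketo ester 8 (not isolated)
Conditions: NaOEt (4 equiv), EtOH/THF, 65 °C, Ar; 1 M HCl quench; crude, p-TsOH·H2O (10 mol %), PhMe, 80 °C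
Reagents that add atoms: none
Why: Crossed Claisen condensation of the methyl ketone with non-enolisable diethyl oxalate and acid-catalysed cyclodehydration is the standard chromone-2-carboxylate synthesis, the single free phenol makes ring C closure unambiguous, and catalytic anhydrous acid spares a ketal that needs hot aqueous acid for cleavage.

**Step 6**
Reactants: 9 ethyl 5,6-(diphenylmethylenedioxy)-7,8-dimethoxy-4-oxo-4H-chromene-2-carboxylate
Product: 10 2-(hydroxymethyl)-5,6-(diphenylmethylenedioxy)-7,8-dimethoxychromone
Conditions: NaBH4 (1.5 equiv), THF/EtOH, 0 °C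
Reagents that add atoms: none
Why: Chemoselective borohydride reduction: the ester on the electron-poor C2 is reduced at 0 °C as in other chromone-2-carboxylates, whereas the C4 carbonyl is a vinylogous ester and stays untouched.

**Step 7**
Reactants: 10 2-(hydroxymethyl)-5,6-(diphenylmethylenedioxy)-7,8-dimethoxychromone
Product: 11 5,6-(diphenylmethylenedioxy)-7,8-dimethoxy-4-oxo-4H-chromene-2-carbaldehyde
Conditions: Dess–Martin periodinane (1.2 equiv), CH2Cl2, 0 °C → rt
Reagents that add atoms: none
Why: Dess–Martin oxidation converts the primary allylic-type alcohol into the aldehyde under neutral, water-free conditions that avoid hydrate formation, over-oxidation and ketal loss.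

**Step 8**
Reactants: 11 5,6-(diphenylmethylenedioxy)-7,8-dimethoxy-4-oxo-4H-chromene-2-carbaldehyde
Product: 12 2-ethynyl-5,6-(diphenylmethylenedioxy)-7,8-dimethoxychromone
Conditions: TMSCHN2 (1.2 equiv), LDA (1.2 equiv, commercial solution), THF, −78 °C; then 11, −78 → 0 °C; H2O quench
Reagents that add atoms: (trimethylsilyl)diazomethane, C[Si](C)(C)C=[N+]=[N-]
Why: Colvin rearrangement (the aprotic relative of the Seyferth–Gilbert homologation): the lithiated diazo reagent adds to the aldehyde, the most electrophilic carbonyl present, silanolate and nitrogen are lost and the alkylidene carbene undergoes a 1,2-hydrogen shift, while the absence of methanol and carbonate prevents conjugate addition to the pyrone or to the new enyne.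

**Step 9**
Reactants: 13 3-bromofuran
Product: 14 3-methoxyfuran
Conditions: NaOMe (3 equiv), CuBr (10 mol %), MeOH/NMP, 105 °C, sealed vessel; distillation
Reagents that add atoms: sodium methoxide, C[O-].[Na+]
Why: Copper-catalysed Ullmann-type methoxylation of a heteroaryl bromide, as used for 3-bromothiophene and 3-bromofuran, replaces bromine at C3 without touching the ring, and the volatile product is isolated by distillation from base.

**Step 10**
Reactants: 12 2-ethynyl-5,6-(diphenylmethylenedioxy)-7,8-dimethoxychromone; 14 3-methoxyfuran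
Product: 16 5,6-(diphenylmethylenedioxy)-3'-hydroxy-7,8,4'-trimethoxyflavone, via oxanorbornadiene adduct 15 (not isolated)
Conditions: 14 (5 equiv), Yb(OTf)3 (10 mol %), 4 Å MS, CH2Cl2, 40 °C, sealed tube, Ar; then PPTS (20 mol %), rt
Reagents that add atoms: none
Why: Proposed new method: Yb(III) bound to the C4 carbonyl (assisted by the C5 ketal oxygen) increases the pyrylium character of ring C and polarises the C≡C–C2=C3–C4=O chain so that the terminal alkyne carbon is its electrophilic end; furan C2, the most nucleophilic carbon of 14 (α to the ring oxygen, β to the methoxy donor), bonds to it (C2'–C3') while furan C5 bonds to the internal alkyne carbon (C1'–C6') in an asynchronous normal-demand [4+2] cycloaddition. The closest known reaction type is the Diels–Alder addition of alkoxyfurans to propiolates or acetylenedicarboxylates with acid isomerisation of the 7-oxanorbornadiene to a phenol; an alkyne activated only through a chromone has not been used as the dienophile. Ring B closes as a six-membered carbocycle by intermolecular suprafacial cycloaddition, giving the "para" adduct 15 with the methoxy carbon C4' opposite the chromonyl carbon C1'. Acid then ionises the C6'–O bond, because the resulting arenium-type cation carries its charge on C2', C4' and C6' and is stabilised by the C4' methoxy group, whereas cleavage of C3'–O would place charge on C1' next to the electron-poor chromone and leave the methoxy group on an uncharged carbon; loss of the C3' proton from this cation gives the 3'-phenol directly, without any hydride shift, and makes the sequence irreversible. The two bridgehead stereocentres of racemic 15 disappear on aromatisation, so no stereocontrol is required. The step needs the right orientation of addition, the right direction of bridge opening and attack on the alkyne in preference to the C2=C3 bond: the first two are fixed by the 3-methoxy group, the third by the unhindered terminal alkyne and by the loss of pyrone conjugation that addition to the trisubstituted C2=C3 bond would cost.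

**Step 11**
Reactants: 16 5,6-(diphenylmethylenedioxy)-3'-hydroxy-7,8,4'-trimethoxyflavone
Product: 17 5,6,3'-trihydroxy-7,8,4'-trimethoxyflavone
Conditions: H2 (1 atm), 10 % Pd/C, THF/MeOH, rt
Reagents that add atoms: none
Why: Catalytic hydrogenolysis cleaves the two doubly benzylic C–O bonds of the diphenylmethylene ketal under neutral conditions, which leave the flavone C2=C3 bond, the three methyl ethers and the oxidation-prone 5,6-catechol intact.

**Compound list**

1 | 2,3-dimethoxyphenol | COc1cccc(O)c1OC | starting material
2 | 2,3-dimethoxy-1,4-benzoquinone | COC1=C(OC)C(=O)C=CC1=O | intermediate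
3 | 5,6-dimethoxybenzene-1,2,4-triyl triacetate | COc1c(OC)c(OC(C)=O)c(OC(C)=O)cc1OC(C)=O | intermediate
4 | 3-acetyl-4-hydroxy-5,6-dimethoxy-1,2-phenylene diacetate (Fries diacetate, not isolated) | CC(=O)c1c(O)c(OC)c(OC)c(OC(C)=O)c1OC(C)=O | intermediate
5 | 2,3,6-trihydroxy-4,5-dimethoxyacetophenone | CC(=O)c1c(O)c(O)c(OC)c(OC)c1O | intermediate
6 | 1-(5-hydroxy-6,7-dimethoxy-2,2-diphenyl-1,3-benzodioxol-4-yl)ethanone | CC(=O)c1c(O)c(OC)c(OC)c2OC(c3ccccc3)(c3ccccc3)Oc12 | intermediate
7 | diethyl oxalate | CCOC(=O)C(=O)OCC | starting material
8 | ethyl 4-(5-hydroxy-6,7-dimethoxy-2,2-diphenyl-1,3-benzodioxol-4-yl)-2,4-dioxobutanoate (diketo ester, not isolated) | CCOC(=O)C(=O)CC(=O)c1c(O)c(OC)c(OC)c2OC(c3ccccc3)(c3ccccc3)Oc12 | intermediate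
9 | ethyl 5,6-(diphenylmethylenedioxy)-7,8-dimethoxy-4-oxo-4H-chromene-2-carboxylate | CCOC(=O)c1cc(=O)c2c3OC(c4ccccc4)(c4ccccc4)Oc3c(OC)c(OC)c2o1 | intermediate
10 | 2-(hydroxymethyl)-5,6-(diphenylmethylenedioxy)-7,8-dimethoxychromone | OCc1cc(=O)c2c3OC(c4ccccc4)(c4ccccc4)Oc3c(OC)c(OC)c2o1 | intermediate
11 | 5,6-(diphenylmethylenedioxy)-7,8-dimethoxy-4-oxo-4H-chromene-2-carbaldehyde | O=Cc1cc(=O)c2c3OC(c4ccccc4)(c4ccccc4)Oc3c(OC)c(OC)c2o1 | intermediate
12 | 2-ethynyl-5,6-(diphenylmethylenedioxy)-7,8-dimethoxychromone | C#Cc1cc(=O)c2c3OC(c4ccccc4)(c4ccccc4)Oc3c(OC)c(OC)c2o1 | intermediate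
13 | 3-bromofuran | Brc1ccoc1 | starting material
14 | 3-methoxyfuran | COc1ccoc1 | intermediate
15 | 2-(5-methoxy-7-oxabicyclo[2.2.1]hepta-2,5-dien-2-yl)-5,6-(diphenylmethylenedioxy)-7,8-dimethoxychromone (racemic, one enantiomer drawn, not isolated) | COC1=C[C@H]2O[C@@H]1C=C2c1cc(=O)c2c3OC(c4ccccc4)(c4ccccc4)Oc3c(OC)c(OC)c2o1 | intermediate
16 | 5,6-(diphenylmethylenedioxy)-3'-hydroxy-7,8,4'-trimethoxyflavone | COc1ccc(-c2cc(=O)c3c4OC(c5ccccc5)(c5ccccc5)Oc4c(OC)c(OC)c3o2)cc1O | intermediate
17 | 5,6,3'-trihydroxy-7,8,4'-trimethoxyflavone | COc1ccc(-c2cc(=O)c3c(O)c(O)c(OC)c(OC)c3o2)cc1O | target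

Total step count: 11
Longest linear sequence: 10 (steps 1–8, 10, 11)

**Steps most likely to fail**

**Step 10.**
- Risk: the chromone-conjugated alkyne may be too weak a dienophile. Several processes could then outrun aromatisation: cycloreversion, Lewis-acid-induced oligomerisation of the furan, a second cycloaddition onto the strained adduct, or a stepwise conjugate attack that ends in proton loss from furan C2 instead of ring closure.
- Fallback (known chemistry): it sets out from 6. Claisen–Schmidt condensation with commercial 3-benzyloxy-4-methoxybenzaldehyde (KOH, EtOH, rt) should give (E)-3-(3-benzyloxy-4-methoxyphenyl)-1-(5-hydroxy-6,7-dimethoxy-2,2-diphenyl-1,3-benzodioxol-4-yl)prop-2-en-1-one F1. Oxidative cyclisation with catalytic I2 in DMSO at 120 °C should then give 3'-benzyloxy-5,6-(diphenylmethylenedioxy)-7,8,4'-trimethoxyflavone F2. Hydrogenolysis under the conditions of step 11 removes the benzyl ether and the ketal together and comes back to the route at 17.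

**Step 8.**
- Risk: the lithiated diazo reagent may attack the pyrone ring instead of the aldehyde, or the basic medium may open ring C or oligomerise the electrophilic enyne.
- Fallback: it sets out from 11 and avoids carbanions. Ramirez olefination (CBr4, PPh3, CH2Cl2, 0 °C) should give 2-(2,2-dibromovinyl)-5,6-(diphenylmethylenedioxy)-7,8-dimethoxychromone F3. Palladium-catalysed hydrogenolysis of the more accessible C–Br bond (Bu3SnH, Pd(PPh3)4 cat., PhMe, rt) should give 2-[(Z)-2-bromovinyl]-5,6-(diphenylmethylenedioxy)-7,8-dimethoxychromone F4. Its anti-periplanar H and Br allow elimination with DBU in CH2Cl2 at rt, which comes back to the route at 12.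

**Step 3.**
- Risk: C-acylation at the crowded carbon between two acyloxy groups may be slow, so that ether cleavage by the Lewis acid or aerial oxidation of the liberated hydroxyhydroquinone takes over.
- Fallback: it sets out from 3. Acid methanolysis (HCl, MeOH, Ar, reflux) should give 5,6-dimethoxybenzene-1,2,4-triol F5, a far more nucleophilic arene. Houben–Hoesch acylation (MeCN, ZnCl2, HCl gas, Et2O, 0 °C) should give 1-(2,3,6-trihydroxy-4,5-dimethoxyphenyl)ethaniminium chloride F6. Hydrolysis of this salt in hot water comes back to the route at 5.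

**Further compounds**

F1 | step 10 | (E)-3-(3-benzyloxy-4-methoxyphenyl)-1-(5-hydroxy-6,7-dimethoxy-2,2-diphenyl-1,3-benzodioxol-4-yl)prop-2-en-1-one | COc1ccc(/C=C/C(=O)c2c(O)c(OC)c(OC)c3OC(c4ccccc4)(c4ccccc4)Oc23)cc1OCc1ccccc1
F2 | step 10 | 3'-benzyloxy-5,6-(diphenylmethylenedioxy)-7,8,4'-trimethoxyflavone | COc1ccc(-c2cc(=O)c3c4OC(c5ccccc5)(c5ccccc5)Oc4c(OC)c(OC)c3o2)cc1OCc1ccccc1
F3 | step 8 | 2-(2,2-dibromovinyl)-5,6-(diphenylmethylenedioxy)-7,8-dimethoxychromone | BrC(Br)=Cc1cc(=O)c2c3OC(c4ccccc4)(c4ccccc4)Oc3c(OC)c(OC)c2o1
F4 | step 8 | 2-[(Z)-2-bromovinyl]-5,6-(diphenylmethylenedioxy)-7,8-dimethoxychromone | Br/C=C\c1cc(=O)c2c3OC(c4ccccc4)(c4ccccc4)Oc3c(OC)c(OC)c2o1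
F5 | step 3 | 5,6-dimethoxybenzene-1,2,4-triol | COc1c(OC)c(O)c(O)cc1O
F6 | step 3 | 1-(2,3,6-trihydroxy-4,5-dimethoxyphenyl)ethaniminium chloride | CC(=[NH2+])c1c(O)c(O)c(OC)c(OC)c1O.[Cl-]
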